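Atom labels: lactone ring O1, C2 (C=O), C3 (quaternary C–O), C4, C5 (OCH2); C7′ is the benzylic carbinol carbon on C4. TBS = tert-butyldimethylsilyl.

**Plan**

- Retrosynthesis: remove three silyl groups; cut the C7′–aryl bond to a C4-formyl lactone and a guaiacyl iodide; derive CHO from a propenyl group; cut C3–CH2Ar (enolate benzylation) and C3–O (enolate hydroxylation); cut C4–propenyl back to furan-2(5H)-one.
- Forward order: the lactone ring is present from the start. Onto it come propenyl at C4, oxygen at C3, the vanillyl group at C3, the formyl group at C4, and last the second guaiacyl ring at C7′.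
- Stereochemistry: C4 from Rh/(S)-BINAP conjugate addition; C3 from benzylation of the enolate anti to the C4 substituent; C7′ from Felkin–Anh addition to the formyl group, governed by C4 and the neighbouring fully substituted C3.
- Enabling feature: C7′ is an exocyclic secondary carbinol carbon bonded to aromatic C1 and to ring C4, next to the fully substituted C3. At the aldehyde level it is an electrophile, like the iodide-bearing aryl carbon, so the two are joined reductively (Ni/Cr). Its β-acyloxy (C5–O1) and β-silyloxy (C3–O) surroundings require the non-basic chromium reagent.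

Key step: step 10

Remark: the enantioface sense of the Rh/(S)-BINAP addition to furan-2(5H)-one is assigned by analogy with cyclic enones and six-membered lactones; should it prove opposite, (R)-BINAP is used and nothing else changes.

**Route**

Step 1
Reactants: 1 furan-2(5H)-one; 2 (E)-prop-1-en-1-ylboronic acid
Product: 3 (S)-4-[(E)-prop-1-en-1-yl]oxolan-2-one
Conditions: [Rh(OH)((S)-BINAP)]2 (1.5 mol %), 2 (3 equiv), dioxane/H2O 10:1, 40 °C
Reagents that add atoms: none
Why: Hayashi–Miyaura Rh(I)-catalysed asymmetric 1,4-addition of an alkenylboronic acid to an unsaturated lactone, in which the propenyl–Rh(BINAP) species inserts one enantioface of the enoate and hydrolysis of the oxa-π-allyl rhodium releases 3, so that the ligand sets C4.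

Step 2
Reactants: 3 (S)-4-[(E)-prop-1-en-1-yl]oxolan-2-one
Product: 5 (3R,4S)-3-hydroxy-4-[(E)-prop-1-en-1-yl]oxolan-2-one, via potassium enolate 4 (not isolated)
Conditions: KHMDS, THF, −78 °C; 3-phenyl-2-(phenylsulfonyl)oxaziridine, −78 °C; AcOH quench
Reagents that add atoms: 3-phenyl-2-(phenylsulfonyl)oxaziridine O=S(=O)(c1ccccc1)N1OC1c1ccccc1
Why: Davis oxidation of the potassium lactone enolate, with oxygen transferred anti to the C4 propenyl group to give the trans-hydroxy lactone; the C3 configuration is erased again in step 7, so only the oxidation level matters here.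

Step 3
Reactants: 5 (3R,4S)-3-hydroxy-4-[(E)-prop-1-en-1-yl]oxolan-2-one
Product: 6 (3R,4S)-3-[(tert-butyldimethylsilyl)oxy]-4-[(E)-prop-1-en-1-yl]oxolan-2-one
Conditions: TBSCl, imidazole, DMF, rt
Reagents that add atoms: tert-butyldimethylsilyl chloride CC(C)(C)[Si](C)(C)Cl
Why: Standard imidazole-mediated silylation of a secondary α-hydroxy lactone, which masks the hydroxyl for the enolate alkylation and later makes O3 non-chelating in the key step.

Step 4
Reactants: 7 vanillin
Product: 8 4-[(tert-butyldimethylsilyl)oxy]-3-methoxybenzaldehyde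
Conditions: TBSCl, imidazole, CH2Cl2, rt
Reagents that add atoms: tert-butyldimethylsilyl chloride CC(C)(C)[Si](C)(C)Cl
Why: Imidazole-mediated silylation of the phenol, which leaves the aldehyde untouched.

Step 5
Reactants: 8 4-[(tert-butyldimethylsilyl)oxy]-3-methoxybenzaldehyde
Product: 9 {4-[(tert-butyldimethylsilyl)oxy]-3-methoxyphenyl}methanol
Conditions: NaBH4, MeOH, 0 °C
Reagents that add atoms: none
Why: Borohydride reduction of an aromatic aldehyde under conditions that the aryl silyl ether tolerates.

Step 6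
Reactants: 9 {4-[(tert-butyldimethylsilyl)oxy]-3-methoxyphenyl}methanol
Product: 10 [4-(bromomethyl)-2-methoxyphenoxy](tert-butyl)dimethylsilane
Conditions: PBr3, Et2O, 0 °C; used at once
Reagents that add atoms: phosphorus tribromide BrP(Br)Br
Why: Conversion of an electron-rich benzylic alcohol into the bromide through its phosphite ester (nucleophilic substitution by bromide), the labile bromide being taken directly into step 7.

Step 7
Reactants: 6 (3R,4S)-3-[(tert-butyldimethylsilyl)oxy]-4-[(E)-prop-1-en-1-yl]oxolan-2-one; 10 [4-(bromomethyl)-2-methoxyphenoxy](tert-butyl)dimethylsilane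
Product: 12 (3S,4S)-3-[(tert-butyldimethylsilyl)oxy]-3-({4-[(tert-butyldimethylsilyl)oxy]-3-methoxyphenyl}methyl)-4-[(E)-prop-1-en-1-yl]oxolan-2-one, via lithium enolate 11 (not isolated)
Conditions: LDA, THF, −78 °C; then 10, DMPU, −78 → −40 °C
Reagents that add atoms: none
Why: C-alkylation of an α-silyloxy lactone enolate by a reactive benzylic bromide, in which the electrophile enters the planar C3 anti to the C4 propenyl group, so that the benzyl group ends trans and the silyloxy group cis to the C4 substituent and the quaternary centre is fixed as 3S.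

Step 8
Reactants: 12 (3S,4S)-3-[(tert-butyldimethylsilyl)oxy]-3-({4-[(tert-butyldimethylsilyl)oxy]-3-methoxyphenyl}methyl)-4-[(E)-prop-1-en-1-yl]oxolan-2-one
Product: 14 (3S,4S)-4-[(tert-butyldimethylsilyl)oxy]-4-({4-[(tert-butyldimethylsilyl)oxy]-3-methoxyphenyl}methyl)-5-oxooxolane-3-carbaldehyde, via secondary ozonide 13 (not isolated)
Conditions: O3, CH2Cl2, −78 °C (Sudan III end point); Me2S, −78 °C → rt; crude aldehyde used directly
Reagents that add atoms: ozone [O-][O+]=O
Why: Ozonolysis (Criegee mechanism) of the only C=C bond with reductive work-up, which leaves the C4 stereocentre untouched, avoids base that would enolise the β-acyloxy aldehyde, and gives acetaldehyde as a volatile co-product.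

Step 9
Reactants: 15 4-iodo-2-methoxyphenol
Product: 16 tert-butyl(4-iodo-2-methoxyphenoxy)dimethylsilane
Conditions: TBSCl, imidazole, DMF, rt
Reagents that add atoms: tert-butyldimethylsilyl chloride CC(C)(C)[Si](C)(C)Cl
Why: Imidazole-mediated phenol silylation, to which the C–I bond is inert.

Step 10
Reactants: 14 (3S,4S)-4-[(tert-butyldimethylsilyl)oxy]-4-({4-[(tert-butyldimethylsilyl)oxy]-3-methoxyphenyl}methyl)-5-oxooxolane-3-carbaldehyde; 16 tert-butyl(4-iodo-2-methoxyphenoxy)dimethylsilane
Product: 18 (3S,4R)-3-[(tert-butyldimethylsilyl)oxy]-4-[(R)-{4-[(tert-butyldimethylsilyl)oxy]-3-methoxyphenyl}(hydroxy)methyl]-3-({4-[(tert-butyldimethylsilyl)oxy]-3-methoxyphenyl}methyl)oxolan-2-one, via arylchromium(III) dichloride 17 (not isolated)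
Conditions: CrCl2 (4 equiv), NiCl2 (2 mol %), 16 (2 equiv), degassed DMF, rt; aqueous work-up
Reagents that add atoms: none
Why: Ni(0), formed from NiCl2 by Cr(II), inserts into the C–I bond of 16, the aryl group passes to chromium (two Cr(II) per aryl) and the arylchromium(III) 17 adds to the formyl carbon C7′ of 14 through a chromium-bound carbonyl, so that two electrophilic carbons are joined reductively. The closest known reaction type is the Nozaki–Hiyama–Kishi (Takai) coupling of aryl iodides with aldehydes. No ring is closed. The new stereocentre C7′ is set by 1,2-induction from ring carbon C4 in a Felkin–Anh transition state: the fully substituted C3 (carrying OTBS, the benzyl group and the lactone carbonyl) stands anti to the incoming aryl group, the carbonyl oxygen lies on the side of the ring CH2 (C5) and the aryl group passes the C4–H, which should give the (R)-carbinol. The step needs selection of CHO over the lactone and three silyl ethers, no enolisation (C4 epimerisation, E1cB opening of the ring by loss of the C5–O carboxylate, loss of silanolate from C3) and the non-chelated facial sense; the non-basic, aldehyde-selective organochromium reagent secures the first two, and the bulky, non-coordinating OTBS group on C3 suppresses the C3–O/C7′=O chelate that would lead to the C7′ epimer.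

Step 11
Reactants: 18 (3S,4R)-3-[(tert-butyldimethylsilyl)oxy]-4-[(R)-{4-[(tert-butyldimethylsilyl)oxy]-3-methoxyphenyl}(hydroxy)methyl]-3-({4-[(tert-butyldimethylsilyl)oxy]-3-methoxyphenyl}methyl)oxolan-2-one
Product: 19 (3S,4R)-3-hydroxy-4-[(R)-hydroxy(4-hydroxy-3-methoxyphenyl)methyl]-3-[(4-hydroxy-3-methoxyphenyl)methyl]oxolan-2-one
Conditions: TBAF, AcOH (1:1, excess), THF, 0 °C → rt
Reagents that add atoms: none
Why: Fluoride-induced cleavage of the two aryl silyl ethers and the tertiary alkyl silyl ether through pentacoordinate silicates, buffered with AcOH so that neither acyl transfer from O1 to the C7′ oxygen (translactonisation) nor quinone-methide formation at the p-hydroxybenzylic carbinol is triggered, and no stereocentre is touched.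

**Compound list**

1 | furan-2(5H)-one | O=C1C=CCO1 | starting material
2 | (E)-prop-1-en-1-ylboronic acid | C/C=C/B(O)O | starting material
3 | (S)-4-[(E)-prop-1-en-1-yl]oxolan-2-one | O=C1C[C@@H](/C=C/C)CO1 | intermediate
4 | potassium enolate of 3 (O-potassium at C2, C2=C3, C4 as in 3) | [K+].[O-]C1=C[C@@H](/C=C/C)CO1 | intermediate
5 | (3R,4S)-3-hydroxy-4-[(E)-prop-1-en-1-yl]oxolan-2-one (OH trans to propenyl) | O=C1[C@H](O)[C@@H](/C=C/C)CO1 | intermediate
6 | (3R,4S)-3-[(tert-butyldimethylsilyl)oxy]-4-[(E)-prop-1-en-1-yl]oxolan-2-one | O=C1[C@H](O[Si](C)(C)C(C)(C)C)[C@@H](/C=C/C)CO1 | intermediate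
7 | vanillin (4-hydroxy-3-methoxybenzaldehyde) | COc1cc(C=O)ccc1O | starting material
8 | 4-[(tert-butyldimethylsilyl)oxy]-3-methoxybenzaldehyde | COc1cc(C=O)ccc1O[Si](C)(C)C(C)(C)C | intermediate
9 | {4-[(tert-butyldimethylsilyl)oxy]-3-methoxyphenyl}methanol | COc1cc(CO)ccc1O[Si](C)(C)C(C)(C)C | intermediate
10 | [4-(bromomethyl)-2-methoxyphenoxy](tert-butyl)dimethylsilane | COc1cc(CBr)ccc1O[Si](C)(C)C(C)(C)C | intermediate
11 | lithium enolate of 6 (O-lithium at C2, C2=C3 bearing OTBS, C4 as in 6) | [Li+].[O-]C1=C(O[Si](C)(C)C(C)(C)C)[C@@H](/C=C/C)CO1 | intermediate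
12 | (3S,4S)-3-[(tert-butyldimethylsilyl)oxy]-3-({4-[(tert-butyldimethylsilyl)oxy]-3-methoxyphenyl}methyl)-4-[(E)-prop-1-en-1-yl]oxolan-2-one (benzyl trans, OTBS cis to propenyl) | COc1cc(C[C@@]2(O[Si](C)(C)C(C)(C)C)C(=O)OC[C@@H]2/C=C/C)ccc1O[Si](C)(C)C(C)(C)C | intermediate
13 | secondary ozonide of 12 (5-methyl-1,2,4-trioxolan-3-yl group on C4 in place of propenyl; mixture at the two ozonide carbons) | COc1cc(C[C@@]2(O[Si](C)(C)C(C)(C)C)C(=O)OC[C@@H]2C3OOC(C)O3)ccc1O[Si](C)(C)C(C)(C)C | intermediate
14 | (3S,4S)-4-[(tert-butyldimethylsilyl)oxy]-4-({4-[(tert-butyldimethylsilyl)oxy]-3-methoxyphenyl}methyl)-5-oxooxolane-3-carbaldehyde | COc1cc(C[C@@]2(O[Si](C)(C)C(C)(C)C)C(=O)OC[C@@H]2C=O)ccc1O[Si](C)(C)C(C)(C)C | intermediate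
15 | 4-iodo-2-methoxyphenol | COc1cc(I)ccc1O | starting material
16 | tert-butyl(4-iodo-2-methoxyphenoxy)dimethylsilane | COc1cc(I)ccc1O[Si](C)(C)C(C)(C)C | intermediate
17 | {4-[(tert-butyldimethylsilyl)oxy]-3-methoxyphenyl}chromium(III) dichloride (DMF-solvated) | COc1cc([Cr](Cl)Cl)ccc1O[Si](C)(C)C(C)(C)C | intermediate
18 | (3S,4R)-3-[(tert-butyldimethylsilyl)oxy]-4-[(R)-{4-[(tert-butyldimethylsilyl)oxy]-3-methoxyphenyl}(hydroxy)methyl]-3-({4-[(tert-butyldimethylsilyl)oxy]-3-methoxyphenyl}methyl)oxolan-2-one | COc1cc(C[C@@]2(O[Si](C)(C)C(C)(C)C)C(=O)OC[C@@H]2[C@@H](O)c2ccc(O[Si](C)(C)C(C)(C)C)c(OC)c2)ccc1O[Si](C)(C)C(C)(C)C | intermediate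
19 | (3S,4R)-3-hydroxy-4-[(R)-hydroxy(4-hydroxy-3-methoxyphenyl)methyl]-3-[(4-hydroxy-3-methoxyphenyl)methyl]oxolan-2-one | COc1cc(C[C@@]2(O)C(=O)OC[C@@H]2[C@@H](O)c2ccc(O)c(OC)c2)ccc1O | target

**Count and risks**

Total step count: 11. Longest linear sequence: 7 steps (steps 1, 2, 3, 7, 8, 10, 11; the vanillin branch, steps 4, 5, 6, 7, 8, 10, 11, is equally long).

Steps most likely to fail:

Step 10. The arylchromium reagent may discriminate poorly between the two faces of the hindered formyl group (Felkin against anti-Felkin or partial chelate delivery), so that both C7′ configurations form. The fallback sets out from 14 (with 16) and comes back at 18. The coupling is run to full conversion without regard to the ratio. The mixture of 18 and its C7′ epimer, (3S,4R)-3-[(tert-butyldimethylsilyl)oxy]-4-[(S)-{4-[(tert-butyldimethylsilyl)oxy]-3-methoxyphenyl}(hydroxy)methyl]-3-({4-[(tert-butyldimethylsilyl)oxy]-3-methoxyphenyl}methyl)oxolan-2-one F1, is oxidised with Dess–Martin periodinane/NaHCO3 in CH2Cl2 to the aryl ketone (3S,4S)-3-[(tert-butyldimethylsilyl)oxy]-4-{4-[(tert-butyldimethylsilyl)oxy]-3-methoxybenzoyl}-3-({4-[(tert-butyldimethylsilyl)oxy]-3-methoxyphenyl}methyl)oxolan-2-one F2. F2 is then reduced under reagent control with 2-methyl-CBS-oxazaborolidine of the appropriate hand and BH3·SMe2 in THF at −20 °C, which should deliver hydride to the face giving the (R)-carbinol 18, with the aryl group acting as the large substituent.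

Step 8. Ozone may attack the electron-rich silyloxy(methoxy)arene in competition with the alkene, and the aldehyde may suffer β-elimination or epimerisation while oxidant residues are removed. The fallback sets out from 12 and comes back at 14. Dihydroxylation of the propenyl C=C with catalytic OsO4/NMO in acetone–water (osmium tetroxide leaves the arene alone) gives the diol (3S,4R)-3-[(tert-butyldimethylsilyl)oxy]-3-({4-[(tert-butyldimethylsilyl)oxy]-3-methoxyphenyl}methyl)-4-(1,2-dihydroxypropyl)oxolan-2-one F3. Cleavage of F3 with NaIO4 in pH 7-buffered THF–water at 0 °C gives 14.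

Step 7. Silicon may migrate from oxygen to carbon in the α-silyloxy enolate (retro-Brook), or the facial control in forming the quaternary centre may be incomplete. The fallback sets out from 5 (with 10) and comes back at 12. The alkoxide–enolate dianion of 5 (LDA, 2.2 equiv, THF/DMPU, −78 → −30 °C) is benzylated with 10, again anti to the propenyl group, to give the tertiary alcohol (3S,4S)-3-hydroxy-3-({4-[(tert-butyldimethylsilyl)oxy]-3-methoxyphenyl}methyl)-4-[(E)-prop-1-en-1-yl]oxolan-2-one F4. F4 is silylated with TBSOTf/2,6-lutidine in CH2Cl2 to give 12.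

**Further compounds**

F1 | step 10 | (3S,4R)-3-[(tert-butyldimethylsilyl)oxy]-4-[(S)-{4-[(tert-butyldimethylsilyl)oxy]-3-methoxyphenyl}(hydroxy)methyl]-3-({4-[(tert-butyldimethylsilyl)oxy]-3-methoxyphenyl}methyl)oxolan-2-one | COc1cc(C[C@@]2(O[Si](C)(C)C(C)(C)C)C(=O)OC[C@@H]2[C@H](O)c2ccc(O[Si](C)(C)C(C)(C)C)c(OC)c2)ccc1O[Si](C)(C)C(C)(C)C
F2 | step 10 | (3S,4S)-3-[(tert-butyldimethylsilyl)oxy]-4-{4-[(tert-butyldimethylsilyl)oxy]-3-methoxybenzoyl}-3-({4-[(tert-butyldimethylsilyl)oxy]-3-methoxyphenyl}methyl)oxolan-2-one | COc1cc(C[C@@]2(O[Si](C)(C)C(C)(C)C)C(=O)OC[C@@H]2C(=O)c2ccc(O[Si](C)(C)C(C)(C)C)c(OC)c2)ccc1O[Si](C)(C)C(C)(C)C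
F3 | step 8 | (3S,4R)-3-[(tert-butyldimethylsilyl)oxy]-3-({4-[(tert-butyldimethylsilyl)oxy]-3-methoxyphenyl}methyl)-4-(1,2-dihydroxypropyl)oxolan-2-one (ring centres as in 12; mixture at the two diol carbons) | COc1cc(C[C@@]2(O[Si](C)(C)C(C)(C)C)C(=O)OC[C@@H]2C(O)C(C)O)ccc1O[Si](C)(C)C(C)(C)C
F4 | step 7 | (3S,4S)-3-hydroxy-3-({4-[(tert-butyldimethylsilyl)oxy]-3-methoxyphenyl}methyl)-4-[(E)-prop-1-en-1-yl]oxolan-2-one | COc1cc(C[C@@]2(O)C(=O)OC[C@@H]2/C=C/C)ccc1O[Si](C)(C)C(C)(C)C
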